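**Strategy.** The butenolide ring (O–C16–C17–C18–C19) is treated as a C16 propargylic alcohol whose C17≡C18 alkyne takes up one carbon (C17′) at C17 and carbon dioxide (C19) at C18 from opposite faces. One operation, an alkoxide-directed anti-carbomagnesiation with a silylmethyl Grignard reagent followed by carboxylation and lactonisation, should form C17–C17′, C18–C19 and O–C19 and close the ring, with the silane as a latent C17′ hydroxyl. Its precursor is the (R)-C16 secondary alcohol with a terminal alkyne, already carrying the sclareolide-derived Δ8,9-decalin and the (E)-C13=C14 alkene with C13′–OH as a TBDPS ether; the same directed carbomagnesiation, used earlier on a pentynol, sets that alkene.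

Key step: step 13

Remark (labels): C8=C9 is the ring alkene of the decalin, C11–C12 the tether, C13(=C14) carries the C13′ hydroxymethyl, C15 is the methylene next to the C16 carbinol, C17(C17′)=C18, C19 is the lactone carbonyl. "Dec" = (4aS,8aS)-2,5,5,8a-tetramethyl-3,4,4a,5,6,7,8,8a-octahydronaphthalen-1-yl, attached through C9.

Remark (assumption): the TBS ether of 3-butyn-1-ol (5) is taken as a purchased compound; if it had to be made, one silylation step would be added.

Remark (numbering): carbon–metal species formed in the flask are numbered; O–metal salts of numbered alcohols are not numbered separately.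

Remark (design): C13′ carries TBDPS so that the primary TBS ether on C16–O can be removed selectively and the group survives the Tamao conditions. The C16 alkoxide is formed before copper is added. The ynone is reached through the aldehyde, which avoids a chlorite oxidation next to the electron-rich C8=C9 alkene.

**Step 1**
Reactants: 1 (+)-sclareolide
Product: 2 methyl 2-Dec-acetate
Conditions: conc. H2SO4, MeOH, rt; AgNO3–SiO2 chromatography if minor alkene isomers persist
Reagents that add atoms: methanol, CO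
Why: Acid-mediated E1 opening of the tertiary C8–O lactone bond with in situ Fischer esterification, run under equilibrating conditions, should funnel the alkene isomers to the tetrasubstituted C8=C9 olefin as the thermodynamic sink while C5 and C10 stay untouched.

**Step 2**
Reactants: 2 methyl 2-Dec-acetate
Product: 3 2-Dec-ethan-1-ol
Conditions: LiAlH4, THF, 0 °C → rt
Reagents that add atoms: none
Why: Hydride reduction of the unconjugated ester to the primary alcohol leaves the isolated tetrasubstituted alkene alone.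

**Step 3**
Reactants: 3 2-Dec-ethan-1-ol
Product: 4 1-bromo-2-Dec-ethane
Conditions: CBr4, PPh3, CH2Cl2, 0 °C
Reagents that add atoms: carbon tetrabromide, BrC(Br)(Br)Br
Why: The Appel reaction converts the unhindered primary alcohol into the bromide under neutral conditions that do not touch the C8=C9 alkene.

**Step 4**
Reactants: 5 tert-butyl(but-3-yn-1-yloxy)dimethylsilane
Product: 7 5-[(tert-butyldimethylsilyl)oxy]pent-2-yn-1-ol, via lithium alkynide 6 (not isolated)
Conditions: n-BuLi, THF, −78 °C; (CH2O)n, −78 °C → rt; H2O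
Reagents that add atoms: formaldehyde (as paraformaldehyde), C=O
Why: Deprotonation of the terminal alkyne and hydroxymethylation of the lithium acetylide with formaldehyde is a standard one-carbon homologation that the silyl ether tolerates.

**Step 5**
Reactants: 4 1-bromo-2-Dec-ethane; 7 5-[(tert-butyldimethylsilyl)oxy]pent-2-yn-1-ol
Product: 10 (E)-5-[(tert-butyldimethylsilyl)oxy]-2-(2-Dec-ethyl)pent-2-en-1-ol, via homoallylic Grignard reagent 8 (not isolated), via chelated vinylmagnesium alkoxide 9 (not isolated)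
Conditions: 4 (2 equiv), Mg, I2 (cat.), THF, rt → 45 °C; 7, i-PrMgCl (1.0 equiv), THF, 0 °C; combine, CuI (15 mol%), 0 °C → rt; aq. NH4Cl
Reagents that add atoms: none
Why: In this copper-catalysed anti-carbomagnesiation of a propargylic alcohol, the C13′ magnesium alkoxide directs C12 to the proximal alkyne carbon C13 and holds magnesium on C14 in a five-membered chelate, so protonation should give the (E)-alkene with C12 cis to C15.

**Step 6**
Reactants: 10 (E)-5-[(tert-butyldimethylsilyl)oxy]-2-(2-Dec-ethyl)pent-2-en-1-ol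
Product: 11 tert-butyl{[(E)-5-[(tert-butyldimethylsilyl)oxy]-2-(2-Dec-ethyl)pent-2-en-1-yl]oxy}diphenylsilane
Conditions: TBDPSCl, imidazole, CH2Cl2, rt
Reagents that add atoms: tert-butyl(chloro)diphenylsilane, CC(C)(C)[Si](Cl)(c1ccccc1)c1ccccc1
Why: Imidazole-mediated silylation of the primary allylic alcohol installs a TBDPS ether that survives the acid used next to free C16–OH.

**Step 7**
Reactants: 11 tert-butyl{[(E)-5-[(tert-butyldimethylsilyl)oxy]-2-(2-Dec-ethyl)pent-2-en-1-yl]oxy}diphenylsilane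
Product: 12 (E)-4-{[(tert-butyldiphenylsilyl)oxy]methyl}-6-Dec-hex-3-en-1-ol
Conditions: CSA (10 mol%), MeOH/CH2Cl2 (1:1), 0 °C
Reagents that add atoms: none
Why: Acid-catalysed methanolysis cleaves the primary TBS ether far faster than the bulkier, more acid-stable TBDPS ether.

**Step 8**
Reactants: 12 (E)-4-{[(tert-butyldiphenylsilyl)oxy]methyl}-6-Dec-hex-3-en-1-ol
Product: 13 (E)-4-{[(tert-butyldiphenylsilyl)oxy]methyl}-6-Dec-hex-3-enal
Conditions: Dess–Martin periodinane, NaHCO3, CH2Cl2, 0 °C → rt; used crude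
Reagents that add atoms: none
Why: Buffered Dess–Martin oxidation gives the β,γ-unsaturated aldehyde under non-basic conditions that should not move the C13=C14 alkene into conjugation.

**Step 9**
Reactants: 13 (E)-4-{[(tert-butyldiphenylsilyl)oxy]methyl}-6-Dec-hex-3-enal; 14 trimethylsilylacetylene
Product: 16 (5E)-6-{[(tert-butyldiphenylsilyl)oxy]methyl}-8-Dec-1-(trimethylsilyl)oct-5-en-1-yn-3-ol (both C16 epimers), via lithium (trimethylsilyl)acetylide 15 (not isolated)
Conditions: 14, n-BuLi, THF, −78 °C; 13, −78 °C; H2O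
Reagents that add atoms: none
Why: 1,2-Addition of the lithium acetylide to the aldehyde at low temperature should outpace enolisation, and the C16 epimer mixture does not matter because C16 is oxidised next.

**Step 10**
Reactants: 16 (5E)-6-{[(tert-butyldiphenylsilyl)oxy]methyl}-8-Dec-1-(trimethylsilyl)oct-5-en-1-yn-3-ol
Product: 17 (E)-6-{[(tert-butyldiphenylsilyl)oxy]methyl}-8-Dec-1-(trimethylsilyl)oct-5-en-1-yn-3-one
Conditions: Dess–Martin periodinane, NaHCO3, CH2Cl2, 0 °C
Reagents that add atoms: none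
Why: Dess–Martin oxidation converts the secondary propargylic alcohol into the ynone under buffered, non-basic conditions.

**Step 11**
Reactants: 17 (E)-6-{[(tert-butyldiphenylsilyl)oxy]methyl}-8-Dec-1-(trimethylsilyl)oct-5-en-1-yn-3-one
Product: 18 (3R,5E)-6-{[(tert-butyldiphenylsilyl)oxy]methyl}-8-Dec-1-(trimethylsilyl)oct-5-en-1-yn-3-ol
Conditions: Ru[(R,R)-TsDPEN](p-cymene) (3 mol%), i-PrOH, rt
Reagents that add atoms: none
Why: In this Noyori asymmetric transfer hydrogenation of an alkynyl ketone, the (R,R)-TsDPEN–ruthenium hydride distinguishes the alkynyl from the alkyl substituent and should deliver hydride to the face that gives the (R)-carbinol at C16, under base-free conditions that spare the skipped alkene.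

**Step 12**
Reactants: 18 (3R,5E)-6-{[(tert-butyldiphenylsilyl)oxy]methyl}-8-Dec-1-(trimethylsilyl)oct-5-en-1-yn-3-ol
Product: 19 (3R,5E)-6-{[(tert-butyldiphenylsilyl)oxy]methyl}-8-Dec-oct-5-en-1-yn-3-ol
Conditions: K2CO3 (0.3 equiv), MeOH, rt
Reagents that add atoms: none
Why: Carbonate-catalysed methanolysis of the alkynyl C–Si bond frees the terminal alkyne without affecting the TBDPS ether or the C16 stereocentre.

**Step 13**
Reactants: 19 (3R,5E)-6-{[(tert-butyldiphenylsilyl)oxy]methyl}-8-Dec-oct-5-en-1-yn-3-ol; 20 (chloromethyl)isopropoxydimethylsilane; 21 carbon dioxide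
Product: 25 (5R)-5-[(2E)-3-{[(tert-butyldiphenylsilyl)oxy]methyl}-5-Dec-pent-2-en-1-yl]-4-{[isopropoxy(dimethyl)silyl]methyl}furan-2(5H)-one, via silylmethyl Grignard reagent 22 (not isolated), via oxamagnesacycle 23 (not isolated), via cis-hydroxy acid 24 (not isolated)
Conditions: 20, Mg, THF → 22 (5 equiv); 19, CuI (30 mol%), THF, −20 °C → rt; CO2 (1 atm), 0 °C → rt; aq. citric acid (pH 4)
Reagents that add atoms: none
Why: The first equivalent of 22 turns C16–OH into its magnesium alkoxide, and a copper(I)-derived organometallic then transfers the silylmethyl group to the proximal alkyne carbon C17 while magnesium ends on C18 on the alkoxide side, giving the five-membered oxamagnesacycle 23 (net anti-addition). Carbon dioxide inserts into the C18–Mg bond with retention, so the carboxylate is cis to C16–O, and on acidification hydroxy acid 24 closes the butenolide by 5-exo-trig acyl substitution (O16 onto C19). The closest known reaction type is the copper-catalysed anti-carbomagnesiation of propargylic alcohols with electrophilic trapping of the chelated vinylmagnesium, including carboxylation to butenolides, and the (alkoxysilyl)methyl Grignard reagent is an established hydroxymethyl-anion equivalent. No stereocentre is formed; C16, set in step 11, has no bond broken and becomes epimerisable only once the lactone exists, so the work-up is kept weakly acidic. The step needs regioselectivity (carbon to C17, metal to C18) and anti-stereoselectivity, both secured by the C16 alkoxide chelate, and chemoselectivity, which follows because the C8=C9 and C13=C14 alkenes and the TBDPS ether carry no directing alkoxide.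

**Step 14**
Reactants: 25 (5R)-5-[(2E)-3-{[(tert-butyldiphenylsilyl)oxy]methyl}-5-Dec-pent-2-en-1-yl]-4-{[isopropoxy(dimethyl)silyl]methyl}furan-2(5H)-one
Product: 26 (5R)-5-[(2E)-3-{[(tert-butyldiphenylsilyl)oxy]methyl}-5-Dec-pent-2-en-1-yl]-4-(hydroxymethyl)furan-2(5H)-one
Conditions: 30% aq. H2O2, KHCO3, KF, THF/MeOH (1:1), rt
Reagents that add atoms: hydrogen peroxide, OO
Why: In the Tamao oxidation, hydroperoxide adds to the alkoxysilane and the C17′–Si bond migrates to oxygen with retention, the bicarbonate buffer keeping the medium mild enough to disfavour protodesilylation and epimerisation at C16.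

**Step 15**
Reactants: 26 (5R)-5-[(2E)-3-{[(tert-butyldiphenylsilyl)oxy]methyl}-5-Dec-pent-2-en-1-yl]-4-(hydroxymethyl)furan-2(5H)-one
Product: 27 (5R)-4-(hydroxymethyl)-5-[(2E)-3-(hydroxymethyl)-5-Dec-pent-2-en-1-yl]furan-2(5H)-one (CNP0238475.3)
Conditions: HF·pyridine, pyridine, THF, 0 °C → rt
Reagents that add atoms: none
Why: Fluoride cleavage of the TBDPS ether with pyridine-buffered HF is non-basic, so the butenolide and its epimerisable C16–H should be unaffected.

**Compound list**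

1 | (+)-sclareolide | C[C@]12OC(=O)C[C@@H]1[C@@]3(C)CCCC(C)(C)[C@@H]3CC2 | starting material
2 | methyl 2-Dec-acetate | CC1=C(CC(=O)OC)[C@@]2(C)CCCC(C)(C)[C@@H]2CC1 | intermediate
3 | 2-Dec-ethan-1-ol | CC1=C(CCO)[C@@]2(C)CCCC(C)(C)[C@@H]2CC1 | intermediate
4 | 1-bromo-2-Dec-ethane | CC1=C(CCBr)[C@@]2(C)CCCC(C)(C)[C@@H]2CC1 | intermediate
5 | tert-butyl(but-3-yn-1-yloxy)dimethylsilane | C#CCCO[Si](C)(C)C(C)(C)C | starting material
6 | {4-[(tert-butyldimethylsilyl)oxy]but-1-yn-1-yl}lithium | [Li]C#CCCO[Si](C)(C)C(C)(C)C | intermediate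
7 | 5-[(tert-butyldimethylsilyl)oxy]pent-2-yn-1-ol | OCC#CCCO[Si](C)(C)C(C)(C)C | intermediate
8 | (2-Dec-ethyl)magnesium bromide | CC1=C(CC[Mg]Br)[C@@]2(C)CCCC(C)(C)[C@@H]2CC1 | intermediate
9 | chelated vinylmagnesium alkoxide (2,5-dihydro-1,2-oxamagnesole, Mg on C14, O on C13′) | CC1=C(CCC3=C(CCO[Si](C)(C)C(C)(C)C)[Mg]OC3)[C@@]2(C)CCCC(C)(C)[C@@H]2CC1 | intermediate
10 | (E)-5-[(tert-butyldimethylsilyl)oxy]-2-(2-Dec-ethyl)pent-2-en-1-ol | CC1=C(CC/C(=C\CCO[Si](C)(C)C(C)(C)C)CO)[C@@]2(C)CCCC(C)(C)[C@@H]2CC1 | intermediate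
11 | tert-butyl{[(E)-5-[(tert-butyldimethylsilyl)oxy]-2-(2-Dec-ethyl)pent-2-en-1-yl]oxy}diphenylsilane | CC1=C(CC/C(=C\CCO[Si](C)(C)C(C)(C)C)CO[Si](c3ccccc3)(c4ccccc4)C(C)(C)C)[C@@]2(C)CCCC(C)(C)[C@@H]2CC1 | intermediate
12 | (E)-4-{[(tert-butyldiphenylsilyl)oxy]methyl}-6-Dec-hex-3-en-1-ol | CC1=C(CC/C(=C\CCO)CO[Si](c3ccccc3)(c4ccccc4)C(C)(C)C)[C@@]2(C)CCCC(C)(C)[C@@H]2CC1 | intermediate
13 | (E)-4-{[(tert-butyldiphenylsilyl)oxy]methyl}-6-Dec-hex-3-enal | CC1=C(CC/C(=C\CC=O)CO[Si](c3ccccc3)(c4ccccc4)C(C)(C)C)[C@@]2(C)CCCC(C)(C)[C@@H]2CC1 | intermediate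
14 | trimethylsilylacetylene | C#C[Si](C)(C)C | starting material
15 | lithium (trimethylsilyl)acetylide | [Li]C#C[Si](C)(C)C | intermediate
16 | (5E)-6-{[(tert-butyldiphenylsilyl)oxy]methyl}-8-Dec-1-(trimethylsilyl)oct-5-en-1-yn-3-ol, both C16 epimers | CC1=C(CC/C(=C\CC(O)C#C[Si](C)(C)C)CO[Si](c3ccccc3)(c4ccccc4)C(C)(C)C)[C@@]2(C)CCCC(C)(C)[C@@H]2CC1 | intermediate
17 | (E)-6-{[(tert-butyldiphenylsilyl)oxy]methyl}-8-Dec-1-(trimethylsilyl)oct-5-en-1-yn-3-one | CC1=C(CC/C(=C\CC(=O)C#C[Si](C)(C)C)CO[Si](c3ccccc3)(c4ccccc4)C(C)(C)C)[C@@]2(C)CCCC(C)(C)[C@@H]2CC1 | intermediate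
18 | (3R,5E)-6-{[(tert-butyldiphenylsilyl)oxy]methyl}-8-Dec-1-(trimethylsilyl)oct-5-en-1-yn-3-ol | CC1=C(CC/C(=C\C[C@@H](O)C#C[Si](C)(C)C)CO[Si](c3ccccc3)(c4ccccc4)C(C)(C)C)[C@@]2(C)CCCC(C)(C)[C@@H]2CC1 | intermediate
19 | (3R,5E)-6-{[(tert-butyldiphenylsilyl)oxy]methyl}-8-Dec-oct-5-en-1-yn-3-ol (key-step precursor) | CC1=C(CC/C(=C\C[C@@H](O)C#C)CO[Si](c3ccccc3)(c4ccccc4)C(C)(C)C)[C@@]2(C)CCCC(C)(C)[C@@H]2CC1 | intermediate
20 | (chloromethyl)isopropoxydimethylsilane | CC(C)O[Si](C)(C)CCl | starting material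
21 | carbon dioxide | O=C=O | starting material
22 | [(isopropoxydimethylsilyl)methyl]magnesium chloride | CC(C)O[Si](C)(C)C[Mg]Cl | intermediate
23 | oxamagnesacycle (2,5-dihydro-1,2-oxamagnesole, O on C16, Mg on C18, silylmethyl on C17) | CC1=C(CC/C(=C\C[C@H]3O[Mg]C=C3C[Si](C)(C)OC(C)C)CO[Si](c4ccccc4)(c5ccccc5)C(C)(C)C)[C@@]2(C)CCCC(C)(C)[C@@H]2CC1 | intermediate
24 | (2E,4R,6E)-7-{[(tert-butyldiphenylsilyl)oxy]methyl}-9-Dec-4-hydroxy-3-{[isopropoxy(dimethyl)silyl]methyl}nona-2,6-dienoic acid (carboxyl cis to C16) | CC1=C(CC/C(=C\C[C@@H](O)/C(C[Si](C)(C)OC(C)C)=C\C(=O)O)CO[Si](c3ccccc3)(c4ccccc4)C(C)(C)C)[C@@]2(C)CCCC(C)(C)[C@@H]2CC1 | intermediate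
25 | (5R)-5-[(2E)-3-{[(tert-butyldiphenylsilyl)oxy]methyl}-5-Dec-pent-2-en-1-yl]-4-{[isopropoxy(dimethyl)silyl]methyl}furan-2(5H)-one (key-step product) | CC1=C(CC/C(=C\C[C@H]3OC(=O)C=C3C[Si](C)(C)OC(C)C)CO[Si](c4ccccc4)(c5ccccc5)C(C)(C)C)[C@@]2(C)CCCC(C)(C)[C@@H]2CC1 | intermediate
26 | (5R)-5-[(2E)-3-{[(tert-butyldiphenylsilyl)oxy]methyl}-5-Dec-pent-2-en-1-yl]-4-(hydroxymethyl)furan-2(5H)-one | CC1=C(CC/C(=C\C[C@H]3OC(=O)C=C3CO)CO[Si](c4ccccc4)(c5ccccc5)C(C)(C)C)[C@@]2(C)CCCC(C)(C)[C@@H]2CC1 | intermediate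
27 | (5R)-4-(hydroxymethyl)-5-[(2E)-3-(hydroxymethyl)-5-Dec-pent-2-en-1-yl]furan-2(5H)-one (CNP0238475.3) | CC1=C(CC/C(=C\C[C@H]2OC(=O)C=C2CO)CO)[C@@]2(C)CCCC(C)(C)[C@@H]2CC1 | target

**Step count and risk**

Total steps: 15. Longest linear sequence: 14 (steps 1–3 and 5–15, from sclareolide); step 4 is a one-step side branch.

Steps most likely to fail:

1. Step 13. Deprotonation of the terminal C18–H to a magnesium or copper acetylide may compete with carbometalation, and the aggregated vinylmagnesium may take up carbon dioxide incompletely, leaving the protonated 1,1-disubstituted alkene. The fallback reverses the order of the two C–C bonds and sets out from 19. Double deprotonation (n-BuLi, 2.1 equiv, THF, −78 °C) and carboxylation of the acetylide with CO2 should give (4R,6E)-7-{[(tert-butyldiphenylsilyl)oxy]methyl}-9-Dec-4-hydroxynon-6-en-2-ynoic acid F1. Methylation (TMSCHN2, MeOH/toluene) gives methyl ynoate F2. Syn-conjugate addition of the silylmethylcopper reagent made from 22 and CuBr·SMe2 (THF, −78 °C) places C17′ on C17 cis to the new C18–H, so the ester lies cis to C16–O and lactonises on weakly acidic work-up. The route is rejoined at 25.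

2. Step 5. Transfer of a primary alkyl group with β-hydrogens to the internal alkyne may be slow, so that β-hydride loss or homocoupling of the alkylcopper consumes the Grignard reagent before addition. The fallback builds the same alkene by cross-coupling and sets out from 7. Hydroxyl-directed ruthenium-catalysed trans-hydrostannation ([Cp*RuCl]4 cat., Bu3SnH, CH2Cl2) should give (Z)-5-[(tert-butyldimethylsilyl)oxy]-2-(tributylstannyl)pent-2-en-1-ol F3. Iododestannylation (I2, CH2Cl2, 0 °C) gives (Z)-5-[(tert-butyldimethylsilyl)oxy]-2-iodopent-2-en-1-ol F4 with retention. Silylation (TBDPSCl, imidazole) gives the TBDPS ether of the iodide F5. Grignard reagent 8 is transmetalated with ZnBr2 to (2-Dec-ethyl)zinc bromide F6, and Negishi coupling with F5 (Pd(dppf)Cl2, THF, 40 °C) proceeds with retention of alkene geometry. The route is rejoined at 11.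

3. Step 11. The doubly activated C15 methylene of ynone 17 may be deprotonated during oxidation, chromatography or hydrogen transfer, so that the C13=C14 alkene migrates into conjugation before reduction. The fallback avoids any C16 carbonyl next to the alkyne and sets out from 13. Wittig olefination (Ph3P=CHCO2Et, CH2Cl2, rt) should give ethyl (2E,5E)-6-{[(tert-butyldiphenylsilyl)oxy]methyl}-8-Dec-octa-2,5-dienoate F7. DIBAL-H (CH2Cl2, −78 °C) gives (2E,5E)-6-{[(tert-butyldiphenylsilyl)oxy]methyl}-8-Dec-octa-2,5-dien-1-ol F8. Sharpless asymmetric epoxidation (Ti(OiPr)4, D-(−)-diisopropyl tartrate, TBHP, 4 Å MS, CH2Cl2, −20 °C) sets C16 in the (2R,3R)-epoxy alcohol F9. Appel chlorination (PPh3, CCl4, NaHCO3, reflux) gives the epoxy chloride F10. LDA (3.2 equiv, THF, −40 °C) then induces α-chloro carbanion formation, epoxide-opening β-elimination and dehydrochlorination, leaving the C16–O bond intact. The route is rejoined at 19.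

**Further compounds**

F1 | step 13 | (4R,6E)-7-{[(tert-butyldiphenylsilyl)oxy]methyl}-9-Dec-4-hydroxynon-6-en-2-ynoic acid | CC1=C(CC/C(=C\C[C@@H](O)C#CC(=O)O)CO[Si](c3ccccc3)(c4ccccc4)C(C)(C)C)[C@@]2(C)CCCC(C)(C)[C@@H]2CC1
F2 | step 13 | methyl (4R,6E)-7-{[(tert-butyldiphenylsilyl)oxy]methyl}-9-Dec-4-hydroxynon-6-en-2-ynoate | CC1=C(CC/C(=C\C[C@@H](O)C#CC(=O)OC)CO[Si](c3ccccc3)(c4ccccc4)C(C)(C)C)[C@@]2(C)CCCC(C)(C)[C@@H]2CC1
F3 | step 5 | (Z)-5-[(tert-butyldimethylsilyl)oxy]-2-(tributylstannyl)pent-2-en-1-ol | CCCC[Sn](CCCC)(CCCC)/C(CO)=C\CCO[Si](C)(C)C(C)(C)C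
F4 | step 5 | (Z)-5-[(tert-butyldimethylsilyl)oxy]-2-iodopent-2-en-1-ol | I/C(CO)=C\CCO[Si](C)(C)C(C)(C)C
F5 | step 5 | tert-butyl{[(Z)-5-[(tert-butyldimethylsilyl)oxy]-2-iodopent-2-en-1-yl]oxy}diphenylsilane | I/C(CO[Si](c1ccccc1)(c2ccccc2)C(C)(C)C)=C\CCO[Si](C)(C)C(C)(C)C
F6 | step 5 | (2-Dec-ethyl)zinc bromide | CC1=C(CC[Zn]Br)[C@@]2(C)CCCC(C)(C)[C@@H]2CC1
F7 | step 11 | ethyl (2E,5E)-6-{[(tert-butyldiphenylsilyl)oxy]methyl}-8-Dec-octa-2,5-dienoate | CC1=C(CC/C(=C\C/C=C/C(=O)OCC)CO[Si](c3ccccc3)(c4ccccc4)C(C)(C)C)[C@@]2(C)CCCC(C)(C)[C@@H]2CC1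
F8 | step 11 | (2E,5E)-6-{[(tert-butyldiphenylsilyl)oxy]methyl}-8-Dec-octa-2,5-dien-1-ol | CC1=C(CC/C(=C\C/C=C/CO)CO[Si](c3ccccc3)(c4ccccc4)C(C)(C)C)[C@@]2(C)CCCC(C)(C)[C@@H]2CC1
F9 | step 11 | [(2R,3R)-3-{(2E)-3-{[(tert-butyldiphenylsilyl)oxy]methyl}-5-Dec-pent-2-en-1-yl}oxiran-2-yl]methanol | CC1=C(CC/C(=C\C[C@H]3O[C@@H]3CO)CO[Si](c4ccccc4)(c5ccccc5)C(C)(C)C)[C@@]2(C)CCCC(C)(C)[C@@H]2CC1
F10 | step 11 | (2S,3R)-2-(chloromethyl)-3-{(2E)-3-{[(tert-butyldiphenylsilyl)oxy]methyl}-5-Dec-pent-2-en-1-yl}oxirane | CC1=C(CC/C(=C\C[C@H]3O[C@@H]3CCl)CO[Si](c4ccccc4)(c5ccccc5)C(C)(C)C)[C@@]2(C)CCCC(C)(C)[C@@H]2CC1
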